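**Assumption:** the target has no stereocentres and no stereogenic double bonds, so it is achiral and there is no enantiomer to control. The one stereocentre that appears in the route (the carbinol carbon of 12) is formed racemic and destroyed in step 10.

## Retrosynthetic overview

1. Target ⇐ O-acetylation of the 2-hydroxyquinone ⇐ hydrolysis of the 2-methoxyquinone (vinylogous ester).
2. The quinone ring is formed last, by Moore rearrangement (4π opening, 6π closure, oxidation) of a 4-aryl-4-hydroxycyclobutenone. This comes from the key union of an aryllithium (C13 fragment) with 3-isopropyl-4-methoxycyclobutenedione (C8O3 fragment).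
3. Aryl fragment ⇐ mono Br/Li exchange and methylation of a symmetric 2-alkyl-1,3-dibromobenzene ⇐ Cu-catalysed coupling of 2,6-dibromobenzyl bromide with a homoallyl Grignard reagent.
4. Cyclobutenedione ⇐ squaric acid via dimethyl squarate and i-PrMgCl; homoallyl bromide ⇐ 3-methylbut-3-en-1-ol.
5. Ring order: the benzene ring and the four-membered ring are bought; the quinone ring is the only ring built.

## Route

**Step 1**
Reactants: 1, 1,3-dibromobenzene
Product: 2, 1,3-dibromo-2-methylbenzene (2,6-dibromotoluene)
Conditions: LDA (1.05 equiv), THF, −78 °C, 1 h; then MeI, −78 °C → rt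
Reagents that add atoms: iodomethane, CI
Why: Directed ortho-metalation removes the C2–H flanked by two bromines (most acidic site); the aryllithium is stable at −78 °C and is methylated by SN2.

**Step 2**
Reactants: 2, 1,3-dibromo-2-methylbenzene
Product: 3, 1,3-dibromo-2-(bromomethyl)benzene
Conditions: NBS (1.05 equiv), AIBN (cat.), PhCF3, 85 °C
Reagents that add atoms: N-bromosuccinimide, O=C1CCC(=O)N1Br
Why: Wohl–Ziegler radical bromination at the only benzylic C–H position; the electron-poor ring does not undergo ring bromination.

**Step 3**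
Reactants: 4, 3-methylbut-3-en-1-ol
Product: 5, 3-methylbut-3-en-1-yl 4-methylbenzenesulfonate
Conditions: TsCl, Et3N, DMAP (cat.), CH2Cl2, 0 °C → rt
Reagents that add atoms: tosyl chloride, Cc1ccc(cc1)S(Cl)(=O)=O
Why: Standard sulfonylation of a primary alcohol under non-acidic conditions that leave the 1,1-disubstituted alkene untouched.

**Step 4**
Reactants: 5, 3-methylbut-3-en-1-yl tosylate
Product: 6, 4-bromo-2-methylbut-1-ene
Conditions: LiBr (3 equiv), acetone, reflux; distil
Reagents that add atoms: lithium bromide, [Li+].[Br-]
Why: Finkelstein-type SN2 displacement of a primary tosylate; it avoids the acidic conditions (HBr, PBr3) that would isomerise or hydrobrominate the alkene.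

**Step 5**
Reactants: 3, 1,3-dibromo-2-(bromomethyl)benzene; 6, 4-bromo-2-methylbut-1-ene
Product: 7, 1,3-dibromo-2-(4-methylpent-4-en-1-yl)benzene
Conditions: 6, Mg, THF, rt (gives 3-methylbut-3-enylmagnesium bromide); add slowly to 3 with Li2CuCl4 (3 mol %), THF, −20 → 0 °C
Reagents that add atoms: none
Why: Kochi Cu-catalysed sp3–sp3 Grignard coupling; the benzylic bromide reacts far faster than the two aryl C–Br bonds, which are inert to alkyl Grignard/Cu at ≤ 0 °C.

**Step 6**
Reactants: 7, 1,3-dibromo-2-(4-methylpent-4-en-1-yl)benzene
Product: 8, 1-bromo-3-methyl-2-(4-methylpent-4-en-1-yl)benzene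
Conditions: n-BuLi (1.00 equiv, titrated), THF, −78 °C, 20 min; then MeI (3 equiv), −78 °C → rt
Reagents that add atoms: iodomethane, CI
Why: Br/Li exchange on the symmetric dibromide stops cleanly at the mono-lithio stage, and the aryllithium (Li meta to the remaining Br, so no aryne) is methylated by SN2.

**Step 7**
Reactants: 9, squaric acid (3,4-dihydroxycyclobut-3-ene-1,2-dione)
Product: 10, dimethyl squarate (3,4-dimethoxycyclobut-3-ene-1,2-dione)
Conditions: HC(OMe)3, MeOH, reflux
Reagents that add atoms: trimethyl orthoformate, COC(OC)OC; methanol, CO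
Why: Squaric acid is a vinylogous carboxylic acid and is esterified by methanol with orthoformate as water scavenger.

**Step 8**
Reactants: 10, dimethyl squarate
Product: 11, 3-methoxy-4-(propan-2-yl)cyclobut-3-ene-1,2-dione
Conditions: i-PrMgCl (1.1 equiv), THF, −78 °C; then TFAA (1.5 equiv), −78 °C; aq. NH4Cl
Reagents that add atoms: isopropylmagnesium chloride, CC(C)[Mg]Cl
Why: 1,2-addition to one squarate carbonyl, then trifluoroacetylation of the tertiary alkoxide triggers ionisation and hydrolytic loss of methanol (1,3-carbonyl transposition), giving the 3-alkyl-4-methoxy dione.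

**Step 9**
Reactants: 8, 1-bromo-3-methyl-2-(4-methylpent-4-en-1-yl)benzene; 11, 3-methoxy-4-(propan-2-yl)cyclobut-3-ene-1,2-dione
Product: 12, 4-hydroxy-3-methoxy-4-[3-methyl-2-(4-methylpent-4-en-1-yl)phenyl]-2-(propan-2-yl)cyclobut-2-en-1-one (racemic)
Conditions: 8, t-BuLi (2.0 equiv), THF, −78 °C, 30 min; cannulate into 11 in THF, −78 °C; aq. NH4Cl at −78 °C
Reagents that add atoms: none
Why: Br/Li exchange, then 1,2-addition to the more electrophilic carbonyl of 11 (the one next to the OMe-bearing carbon, not part of the vinylogous ester); the new carbinol centre is racemic and is erased in step 10.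

**Step 10**
Reactants: 12, the 4-aryl-4-hydroxycyclobutenone
Product: 13, 2-methoxy-7-methyl-8-(4-methylpent-4-en-1-yl)-3-(propan-2-yl)naphthalene-1,4-dione
Conditions: p-xylene, reflux (138 °C), Ar, 2 h; cool; then Ag2O, K2CO3, rt
Reagents that add atoms: none
Why: Moore rearrangement: 4π ring opening (OH rotating outward) gives an aryl vinylketene, which closes by 6π electrocyclisation onto the only free ortho carbon; tautomerisation gives the hydroquinone and Ag2O oxidises it to the quinone, fixing OMe next to the carbonyl peri to the side chain.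

**Step 11**
Reactants: 13, the 2-methoxyquinone
Product: 14, 2-hydroxy-7-methyl-8-(4-methylpent-4-en-1-yl)-3-(propan-2-yl)naphthalene-1,4-dione (the parent hydroxyquinone, salvipisone)
Conditions: 2 M aq. NaOH, MeOH/THF, rt → 40 °C, under Ar; then cold 1 M HCl to pH 3
Reagents that add atoms: sodium hydroxide/water, [Na+].[OH-]
Why: Addition–elimination at C2 of the vinylogous ester expels methoxide and gives the stabilised hydroxyquinone anion; the isolated alkene is inert to base and to the brief cold acidification.

**Step 12**
Reactants: 14, the 2-hydroxyquinone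
Product: 15, acetylsalvipisone, 2-acetoxy-7-methyl-8-(4-methylpent-4-en-1-yl)-3-(propan-2-yl)naphthalene-1,4-dione
Conditions: Ac2O, pyridine, DMAP (cat.), CH2Cl2, 0 °C → rt
Reagents that add atoms: acetic anhydride, CC(=O)OC(C)=O
Why: O-acylation of the acidic enolic OH of a 2-hydroxy-1,4-naphthoquinone gives the 2-acetoxy-1,4-quinone, as with lawsone and lapachol.

## Compound list

1 | 1,3-dibromobenzene | Brc1cccc(Br)c1 | starting material
2 | 1,3-dibromo-2-methylbenzene | Cc1c(Br)cccc1Br | intermediate
3 | 1,3-dibromo-2-(bromomethyl)benzene | BrCc1c(Br)cccc1Br | intermediate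
4 | 3-methylbut-3-en-1-ol | C=C(C)CCO | starting material
5 | 3-methylbut-3-en-1-yl 4-methylbenzenesulfonate | C=C(C)CCOS(=O)(=O)c1ccc(C)cc1 | intermediate
6 | 4-bromo-2-methylbut-1-ene | C=C(C)CCBr | intermediate
7 | 1,3-dibromo-2-(4-methylpent-4-en-1-yl)benzene | C=C(C)CCCc1c(Br)cccc1Br | intermediate
8 | 1-bromo-3-methyl-2-(4-methylpent-4-en-1-yl)benzene | C=C(C)CCCc1c(C)cccc1Br | intermediate
9 | squaric acid | OC1=C(O)C(=O)C1=O | starting material
10 | dimethyl squarate | COC1=C(OC)C(=O)C1=O | intermediate
11 | 3-methoxy-4-(propan-2-yl)cyclobut-3-ene-1,2-dione | COC1=C(C(C)C)C(=O)C1=O | intermediate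
12 | 4-hydroxy-3-methoxy-4-[3-methyl-2-(4-methylpent-4-en-1-yl)phenyl]-2-(propan-2-yl)cyclobut-2-en-1-one (racemic) | C=C(C)CCCc1c(C)cccc1C1(O)C(OC)=C(C(C)C)C1=O | intermediate
13 | 2-methoxy-7-methyl-8-(4-methylpent-4-en-1-yl)-3-(propan-2-yl)naphthalene-1,4-dione | C=C(C)CCCc1c(C)ccc2c1C(=O)C(OC)=C(C(C)C)C2=O | intermediate
14 | 2-hydroxy-7-methyl-8-(4-methylpent-4-en-1-yl)-3-(propan-2-yl)naphthalene-1,4-dione | C=C(C)CCCc1c(C)ccc2c1C(=O)C(O)=C(C(C)C)C2=O | intermediate
15 | acetylsalvipisone | C=C(C)CCCc1c(C)ccc2c1C(=O)C(OC(C)=O)=C(C(C)C)C2=O | target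

## Summary

**Total steps:** 12.

**Longest linear sequence:** 8 steps (1 → 2 → 3 → 7 → 8 → 12 → 13 → 14 → 15, i.e. steps 1, 2, 5, 6, 9, 10, 11, 12; the chain branch through steps 3, 4 is equally long). The squarate branch contributes 2 steps off the main line.

**Three steps most likely to fail, with fallbacks:**

1. **Step 10 (Moore rearrangement with an ortho-alkyl aryl group).** Steric crowding may slow the 6π closure and let the hydroxyl trap the ketene to give a furanone. Fallback: build the quinone ring by Dötz benzannulation instead. Convert 8 to the aryl(methoxy)carbene chromium complex (t-BuLi; Cr(CO)6; Me3OBF4), react with 3-methylbut-1-yne and oxidise (CAN) to the 3-isopropyl-1,4-naphthoquinone. Then introduce the C2 oxygen via the epoxyquinone (H2O2/Na2CO3, then base-mediated opening) to reach 14.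

2. **Step 6 (mono Br/Li exchange and methylation).** Any unreacted dibromide or dimethylated by-product is a non-polar compound that is hard to separate from 8. Fallback: carry dibromide 7 directly into the coupling (mono-exchange, addition to 11, Moore rearrangement) and install the methyl group last by Pd-catalysed methylation (trimethylboroxine or SnMe4) of the resulting 7-bromoquinone, where the intermediates are polar and separable.

3. **Step 5 (Cu-catalysed benzyl–alkyl coupling beside two aryl bromides).** Homocoupling to the bibenzyl or Br/Mg exchange could erode the yield. Fallback: change the disconnection to the aryl–CH2 bond. Alkylate 2,6-dibromophenyllithium (from 1, LDA, −78 °C) directly with 4-methylpent-4-en-1-yl triflate (from 4-methylpent-4-en-1-ol, Tf2O, 2,6-lutidine) to give 7 in one step, bypassing 2, 3 and 6.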